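The seven-membered carbocycle is disconnected into a C3 unit (C8–C9–C10, the two CH2 groups and the CHCH3) and the arc C7–C6–C5–C1. C1, the ring-fusion carbon, carries the ether oxygen and C7, a cyclopropane CH, lies 1,4 to it, so the arc is a furan. A rhodium vinylcarbenoid cyclopropanation–Cope cascade (formal 4+3) between a siloxyvinyl diazoester and a cyclopenta[b]furan that already holds the quaternary C4 forms both ring bonds and an 8-oxabicyclo[3.2.1]octadiene. The temporary C7–O bond is then cleaved by SN2′ hydride opening, which moves the alkene to C6=C7 for gem-dimethylcyclopropanation and keeps oxygen at C1; acid-mediated union with diformylphloroglucinol closes the bridged aryl ether.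

Key step: step 6

Remark: compounds 1, 2, 6 and 19 are taken as commercially available. Numbering follows the aromadendrane skeleton: C1 O-bearing ring fusion, C4 quaternary carbon, C5 ring-fusion CH, C6/C7 cyclopropane CH, C8/C9 CH2, C10 CHCH3, C7′ benzylic carbon.

Step 1
Reactants: 1 2,3-dibromofuran; 2 2-methylbut-3-en-1-ol
Product: 3 4-(3-bromofuran-2-yl)-2-methylbutanal
Conditions: Pd(OAc)2 (5 mol %), n-Bu4NCl, NaHCO3, DMF, 50 °C
Reagents that add atoms: none
Why: Heck arylation at the more reactive C2–Br of the furan, followed by palladium chain-walking to the enol, should give the γ-aryl aldehyde (redox-relay Heck reaction of an alkenol); the α-centre is left racemic because it is enolised in step 2.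

Step 2
Reactants: 3 4-(3-bromofuran-2-yl)-2-methylbutanal
Product: 4 (S)-4-methyl-5,6-dihydro-4H-cyclopenta[b]furan-4-carbaldehyde
Conditions: Pd(OAc)2 (5 mol %), t-Bu-PHOX (chiral phosphinooxazoline, the enantiomer that gives the S product), Cs2CO3, DMF, 80 °C
Reagents that add atoms: none
Why: Palladium-catalysed asymmetric intramolecular α-arylation of the α-branched aldehyde (5-exo coupling of the enolate with the C3–Br) should close the cyclopentane and create the quaternary C4, whose configuration is set by the chiral ligand.

Step 3
Reactants: 4 (S)-4-methyl-5,6-dihydro-4H-cyclopenta[b]furan-4-carbaldehyde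
Product: 5 (4S)-4-[methoxy(phenyl)methyl]-4-methyl-5,6-dihydro-4H-cyclopenta[b]furan
Conditions: PhLi, THF, −78 °C; then MeI, DMPU, −78 °C to rt
Reagents that add atoms: phenyllithium [Li]c1ccccc1; iodomethane CI
Why: 1,2-Addition of the aryllithium to the non-enolisable aldehyde and Williamson O-methylation of the lithium alkoxide in the same flask; the carbinol configuration is not controlled because this carbon is ionised in step 13.

Step 4
Reactants: 6 methyl 3-oxobutanoate
Product: 7 methyl 2-diazo-3-oxobutanoate
Conditions: 4-acetamidobenzenesulfonyl azide, Et3N, MeCN, 0 °C to rt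
Reagents that add atoms: 4-acetamidobenzenesulfonyl azide CC(=O)Nc1ccc(cc1)S(=O)(=O)N=[N+]=[N-]
Why: Regitz diazo transfer to the active methylene of the β-keto ester.

Step 5
Reactants: 7 methyl 2-diazo-3-oxobutanoate
Product: 8 methyl 3-[(tert-butyldimethylsilyl)oxy]-2-diazobut-3-enoate
Conditions: TBSOTf, Et3N, CH2Cl2, 0 °C
Reagents that add atoms: tert-butyldimethylsilyl trifluoromethanesulfonate CC(C)(C)[Si](C)(C)OS(=O)(=O)C(F)(F)F
Why: Enol silylation of the acetyl group gives the donor/acceptor vinyldiazo ester (silyl enol ether formation).

Step 6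
Reactants: 5 (4S)-4-[methoxy(phenyl)methyl]-4-methyl-5,6-dihydro-4H-cyclopenta[b]furan; 8 methyl 3-[(tert-butyldimethylsilyl)oxy]-2-diazobut-3-enoate
Product: 11 oxa-bridged β-keto ester, via divinylcyclopropane 9 (not isolated), via silyl enol ether 10 (not isolated)
Conditions: Rh2(O2CC7H15)4 (1 mol %), slow addition of 8, hexanes, reflux; then HF·pyridine, THF, 0 °C
Reagents that add atoms: none
Why: The rhodium carbenoid from 8 should cyclopropanate the unsubstituted C6=C7 bond of furan 5 (carbene carbon C8 to the α-carbon C7) on the face anti to the methoxy(phenyl)methyl group at C4, giving cis-divinylcyclopropane 9, whose boat Cope rearrangement breaks C8–C6 and joins the vinyl terminus C10 to C1; cleavage of silyl enol ether 10 then gives 11. The closest known reaction type is the tandem cyclopropanation/Cope rearrangement (formal 4+3 cycloaddition) of siloxyvinyl diazoacetates with furans. The seven-membered carbocycle closes by the [3,3]-sigmatropic shift of the divinylcyclopropane, and the one-atom bridge is the furan oxygen, so the bridgeheads C1 and C7 are necessarily cis. Their absolute sense is controlled by the quaternary C4 (attack anti to its larger substituent), which places the oxygen on the face of the benzylic carbon and C10 on the face of the C4 methyl, as in the target. The step needs regioselectivity (C8 to C7, C10 to the substituted C1), secured by cyclopropanation of the less substituted furan double bond, and chemoselectivity over furan ring opening to trienones, secured by the less electrophilic siloxy-substituted carbenoid.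

Step 7
Reactants: 11 oxa-bridged β-keto ester
Product: 12 C10-methyl β-keto ester
Conditions: NaH, THF, 0 °C; n-BuLi, −78 °C; MeI, −78 to −20 °C
Reagents that add atoms: iodomethane CI
Why: γ-Alkylation of the β-keto ester dianion: C10 should be methylated from the exo face (the side of the oxygen bridge, away from the etheno bridge), which sets the C10 methyl cis to the C1 oxygen.

Step 8
Reactants: 12 C10-methyl β-keto ester
Product: 13 oxa-bridged ketone
Conditions: Me3SnOH, ClCH2CH2Cl, 80 °C; then aq. HCl wash
Reagents that add atoms: none
Why: Mild ester hydrolysis and spontaneous decarboxylation of the β-keto acid remove the auxiliary ester at C8 under conditions that should not epimerise C10.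

Step 9
Reactants: 13 oxa-bridged ketone
Product: 15 oxa-bridged tricyclic ether, via tosylhydrazone 14 (not isolated)
Conditions: TsNHNH2, MeOH, 50 °C; then catecholborane, CHCl3, 0 °C; NaOAc·3H2O, reflux
Reagents that add atoms: none
Why: Tosylhydrazone formation and hydride reduction with loss of sulfinate and N2 (Caglioti-type deoxygenation) convert the C9 carbonyl into CH2 without the strong base that could epimerise C10.

Step 10
Reactants: 15 oxa-bridged tricyclic ether
Product: 16 bicyclic cycloheptenol
Conditions: i-Bu2AlH (3 equiv), Ni(C8H12)2 (bis(1,5-cyclooctadiene)nickel, 10 mol %), Ph2P(CH2)4PPh2, toluene, 60 °C; aq. potassium sodium tartrate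
Reagents that add atoms: none
Why: Nickel-catalysed hydroalumination and β-alkoxide elimination (reductive SN2′ opening of an oxabicyclic alkene): hydride should reach C5 from the exo face, cis to the bridging oxygen, aluminium adds to the less substituted C6, and loss of the C7–O bond gives the C6=C7 alkene and the tertiary C1 alcohol.

Step 11
Reactants: 16 bicyclic cycloheptenol
Product: 17 gem-dibromocyclopropane
Conditions: CHBr3, KOt-Bu, pentane, −20 to 0 °C
Reagents that add atoms: bromoform BrC(Br)Br
Why: Dibromocarbene [2+1] cycloaddition to the cis-disubstituted cycloheptene should occur on the convex face of the cis-fused bicycle (the face of the C1 hydroxyl and H5, away from the C4 methyl), and the hindered tertiary alkoxide is no more reactive towards the carbene than tert-butoxide itself.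

Step 12
Reactants: 17 gem-dibromocyclopropane
Product: 18 gem-dimethylcyclopropyl tertiary alcohol
Conditions: Me2CuLi (excess), Et2O, −20 to 0 °C; then MeI
Reagents that add atoms: lithium dimethylcuprate [Li+].C[Cu-]C; iodomethane CI
Why: Double methylation of the gem-dibromocyclopropane with the cuprate (halogen–copper exchange, 1,2-methyl shift, then alkylation of the cyclopropylcopper with MeI) gives the gem-dimethylcyclopropane without touching the ring stereocentres.

Step 13
Reactants: 18 gem-dimethylcyclopropyl tertiary alcohol; 19 2,4,6-trihydroxybenzene-1,3-dicarbaldehyde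
Product: 21 psiguadial A, via C-benzylated phloroglucinol 20 (not isolated)
Conditions: TsOH·H2O (20 mol %), (CF3)2CHOH, 40 °C
Reagents that add atoms: none
Why: SN1 Friedel–Crafts alkylation of the only free ring position of 19 by the benzylic cation gives 20, and ionisation of the tertiary C1 alcohol with capture by the neighbouring phenol (the cation–phenol closure assumed in the biogenesis) should form the seven-membered bridged aryl ether with phenyl on the less hindered side, over the one-carbon C5 bridge.

Compound list

1 | 2,3-dibromofuran | Brc1occc1Br | starting material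
2 | 2-methylbut-3-en-1-ol (racemic) | C=CC(C)CO | starting material
3 | 4-(3-bromofuran-2-yl)-2-methylbutanal (racemic) | O=CC(C)CCc1occc1Br | intermediate
4 | (S)-4-methyl-5,6-dihydro-4H-cyclopenta[b]furan-4-carbaldehyde | C[C@]1(C=O)CCc2occc21 | intermediate
5 | (4S)-4-[methoxy(phenyl)methyl]-4-methyl-5,6-dihydro-4H-cyclopenta[b]furan (both carbinol epimers) | C[C@]1(C(OC)c3ccccc3)CCc2occc21 | intermediate
6 | methyl 3-oxobutanoate | COC(=O)CC(C)=O | starting material
7 | methyl 2-diazo-3-oxobutanoate | COC(=O)C(=[N+]=[N-])C(C)=O | intermediate
8 | methyl 3-[(tert-butyldimethylsilyl)oxy]-2-diazobut-3-enoate | COC(=O)C(=[N+]=[N-])C(=C)O[Si](C)(C)C(C)(C)C | intermediate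
9 | cis-divinylcyclopropane: cyclopentane-fused 2-oxabicyclo[3.1.0]hex-3-ene; C8 carries CO2Me exo and the 1-(TBS-oxy)vinyl group endo; cyclopropane on the furan face anti to the methoxy(phenyl)methyl group | C=C(O[Si](C)(C)C(C)(C)C)[C@@]1(C(=O)OC)[C@H]2OC3=C([C@H]21)[C@@](C)(C(OC)c4ccccc4)CC3 | intermediate
10 | silyl enol ether cycloadduct: cyclopentane-fused 8-oxabicyclo[3.2.1]octa-2,6-diene, CO2Me on C8, OTBS on C9, oxygen bridge on the face of the C4 benzylic substituent | C1C(O[Si](C)(C)C(C)(C)C)=C(C(=O)OC)[C@@H]2C=C3[C@@](C)(C(OC)c4ccccc4)CC[C@@]31O2 | intermediate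
11 | oxa-bridged β-keto ester (keto form shown; C8 epimers and enol in equilibrium) | C1C(=O)C(C(=O)OC)[C@@H]2C=C3[C@@](C)(C(OC)c4ccccc4)CC[C@@]31O2 | intermediate
12 | C10-methyl β-keto ester (C10 methyl on the side of the oxygen bridge) | C[C@H]1C(=O)C(C(=O)OC)[C@@H]2C=C3[C@@](C)(C(OC)c4ccccc4)CC[C@@]31O2 | intermediate
13 | oxa-bridged ketone (C9 ketone, C10 methyl cis to the oxygen bridge) | C[C@H]1C(=O)C[C@@H]2C=C3[C@@](C)(C(OC)c4ccccc4)CC[C@@]31O2 | intermediate
14 | 4-methylbenzenesulfonylhydrazone of 13 | C[C@H]1C(=NNS(=O)(=O)c5ccc(C)cc5)C[C@@H]2C=C3[C@@](C)(C(OC)c4ccccc4)CC[C@@]31O2 | intermediate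
15 | oxa-bridged tricyclic ether (C9 CH2, C5=C6 alkene, C1–O–C7 bridge) | C[C@H]1CC[C@@H]2C=C3[C@@](C)(C(OC)c4ccccc4)CC[C@@]31O2 | intermediate
16 | cis-fused bicyclo[5.3.0]decenol: tertiary C1 alcohol, H5 and C10 methyl cis to OH, C6=C7 alkene | C[C@H]1CCC=C[C@@H]3[C@@](C)(C(OC)c4ccccc4)CC[C@@]31O | intermediate
17 | gem-dibromocyclopropane (CBr2 on the face of the C1 hydroxyl) | C[C@H]1CC[C@@H]2[C@H]([C@@H]3[C@@](C)(C(OC)c4ccccc4)CC[C@@]31O)C2(Br)Br | intermediate
18 | gem-dimethylcyclopropyl tertiary alcohol (1-hydroxyaromadendrane with methoxy(phenyl)methyl at C4) | C[C@H]1CC[C@@H]2[C@H]([C@@H]3[C@@](C)(C(OC)c4ccccc4)CC[C@@]31O)C2(C)C | intermediate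
19 | 2,4,6-trihydroxybenzene-1,3-dicarbaldehyde (diformylphloroglucinol) | O=Cc1c(O)cc(O)c(C=O)c1O | starting material
20 | C-benzylated diformylphloroglucinol (C7′ bonded to the arene, C1 alcohol still free) | C[C@H]1CC[C@@H]2[C@H]([C@@H]3[C@@](C)([C@@H](c4ccccc4)c4c(O)c(C=O)c(O)c(C=O)c4O)CC[C@@]31O)C2(C)C | intermediate
21 | psiguadial A | C[C@H]1CC[C@@H]2[C@H]([C@@H]3[C@]4(C)CC[C@@]31Oc1c(C=O)c(O)c(C=O)c(O)c1[C@@H]4c1ccccc1)C2(C)C | target

Total step count: 13. Longest linear sequence: 11 steps (steps 1–3 and 6–13); steps 4–5 make the diazo partner.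

Steps most likely to fail

1. Step 6. The electrophilic carbenoid may attack the furan α-carbon and unravel the ring to a trienone instead of closing the cyclopropane, and the two furan faces may be discriminated only partly by C4. The fallback sets out from 5 and comes back at 13. An oxyallyl cation (4+3) cycloaddition of 5 with 1,1,3-trichloropropan-2-one (Et3N, CF3CH2OH) should give the dichloro ketone F1, with the bulky CCl2 terminus on the unhindered C7. Its only enolisable position is C10, so LiN(i-Pr)2 then MeI should give the exo-methyl dichloro ketone F2. Zn–Cu couple with NH4Cl in MeOH would then remove both chlorines to give 13.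

2. Step 13. Capture of the benzylic cation by the doubly formylated, deactivated arene may be slower than 1,2-shift, elimination or internal trapping by the C1 hydroxyl, and the benzylic configuration may not be fully controlled. The fallback sets out from 18 and ends at 21. The far more nucleophilic benzene-1,3,5-triol (TsOH·H2O, (CF3)2CHOH) should give, by the same alkylation and ether closure, the bis-deformyl bridged ether F3. Rieche formylation of both free ring positions (Cl2CHOCH3, TiCl4, CH2Cl2, then water) would then give 21.

3. Step 10. Hydroalumination of the hindered trisubstituted bridging alkene may stall, or aluminium may add at C5, which would cleave the C1–O bond instead of the C7–O bond. The fallback sets out from 15 and comes back at 16. Hydroboration–oxidation (BH3·THF; NaOH, H2O2) should give the exo C6 alcohol F4 with H5 cis to the bridge. Appel-type iodination (I2, PPh3, imidazole) would give the C6 iodide F5, and zinc in AcOH/EtOH would open the bridge by Boord-type reductive β-elimination to 16.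

Further compounds
F1 | step 6 | dichloro ketone of the oxa-bridged tricycle (C8 as CCl2, C9 ketone, C10 CH2) | C1C(=O)C(Cl)(Cl)[C@@H]2C=C3[C@@](C)(C(OC)c4ccccc4)CC[C@@]31O2
F2 | step 6 | C10-methyl dichloro ketone (methyl on the side of the oxygen bridge) | C[C@H]1C(=O)C(Cl)(Cl)[C@@H]2C=C3[C@@](C)(C(OC)c4ccccc4)CC[C@@]31O2
F3 | step 13 | bis-deformyl psiguadial A (bridged resorcinol ether) | C[C@H]1CC[C@@H]2[C@H]([C@@H]3[C@]4(C)CC[C@@]31Oc1cc(O)cc(O)c1[C@@H]4c1ccccc1)C2(C)C
F4 | step 10 | exo C6 alcohol of the saturated oxa-bridged tricycle (OH and H5 on the side of the oxygen bridge) | C[C@H]1CC[C@@H]2[C@@H](O)[C@@H]3[C@@](C)(C(OC)c4ccccc4)CC[C@@]31O2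
F5 | step 10 | endo C6 iodide of the saturated oxa-bridged tricycle | C[C@H]1CC[C@@H]2[C@H](I)[C@@H]3[C@@](C)(C(OC)c4ccccc4)CC[C@@]31O2
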